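**Retrosynthetic overview**
1. The ring carbons, the OMe and the ring methyl all come from one phenol, 2-methoxy-5-methylphenol (1); no ring is formed and the target has no stereocentre.
2. Aryl–C22 disconnection: the chain comes from docosan-1-ol (2) by dehydrative ortho C–H alkylation of 1, giving phenol 3; 1 has only one ortho C–H, so only one regioisomer can form.
3. Key disconnection (C4=O): aerobic para C–H oxygenation of 3 breaks the aromaticity and gives quinone 4 directly; no hydroquinone or polymethoxyarene is built and the quinone itself is never alkylated.

Assumption: the SMILES is read as an n-docosyl (C22) chain on an achiral quinone, so "single enantiomer" means the one achiral compound.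

Step 1
Reactants: 1 2-methoxy-5-methylphenol (1.0 equiv); 2 docosan-1-ol (1.3 equiv)
Product: 3 2-docosyl-6-methoxy-3-methylphenol
Conditions: [(η6-C6H6)(PCy3)(CO)RuH]BF4 (3 mol %), toluene, 110 °C, sealed tube, 16 h
Reagents that add atoms: none
Why: Ruthenium-hydride-catalysed dehydrative ortho C–H alkylation of a phenol with a primary alcohol (phenol-directed ortho-ruthenation, C–O cleavage of the alcohol, C–C bond formation), in which the linear chain can enter only at C6 because the other ortho carbon carries OMe, and water is the only co-product.

Step 2
Reactants: 3 2-docosyl-6-methoxy-3-methylphenol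
Product: 4 3-docosyl-5-methoxy-2-methylcyclohexa-2,5-diene-1,4-dione (target)
Conditions: Co(salen) (salcomine, 20 mol %), O2 (1 atm), DMF/THF 2:1, 40 °C, 8 h
Reagents that add atoms: dioxygen, O=O
Why: Salcomine-catalysed aerobic oxidative dearomatisation (Teuber-type phenol-to-p-quinone oxidation), in which the cobalt–superoxo species forms the phenoxyl radical, oxygenates it at the only free para carbon and the peroxy-dienone collapses to the p-quinone, with the OMe group blocking o-quinone formation and water as the only co-product.

**Compound list**
1 | 2-methoxy-5-methylphenol (5-methylguaiacol) | COc1ccc(C)cc1O | starting material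
2 | docosan-1-ol (behenyl alcohol) | CCCCCCCCCCCCCCCCCCCCCCO | starting material
3 | 2-docosyl-6-methoxy-3-methylphenol | CCCCCCCCCCCCCCCCCCCCCCc1c(C)ccc(OC)c1O | intermediate
4 | 3-docosyl-5-methoxy-2-methylcyclohexa-2,5-diene-1,4-dione | CCCCCCCCCCCCCCCCCCCCCCC1=C(C)C(=O)C=C(OC)C1=O | target

**Total step count:** 2
**Longest linear sequence:** 2

**Steps most likely to fail** (the route has only two steps, so two are ranked and there is no third)

1. Step 1 is the weaker step. The reacting carbon of 1 lies between OH and CH3 and has no second π-donor ortho or para to it, unlike the very electron-rich phenols this catalysis favours; the neighbouring OMe may also bind ruthenium. Fallback, setting out from 2 (together with 1) and returning at 3: oxidise 2 with catalytic TEMPO and PhI(OAc)2 in CH2Cl2 to docosanal F1. Condense F1 with 1 and phenylboronic acid (catalytic propanoic acid, toluene, reflux, Dean–Stark) to give racemic 4-henicosyl-8-methoxy-5-methyl-2-phenyl-4H-1,3,2-benzodioxaborinine F2; here boron delivers the aldehyde to the ortho carbon only. Ionic hydrogenation of the benzylic C–O bond of F2 with Et3SiH/TFA in CH2Cl2, then aqueous work-up, gives 3 and releases phenylboronic acid. This replaces the catalytic C–H/C–O coupling by a boron-templated ortho-hydroxyalkylation followed by reduction.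

2. Step 2 may suffer from poor solubility of the C22 phenol in DMF or from phenoxyl-radical C–C coupling instead of oxygenation. Fallback, setting out from 3 and returning at 4: couple 3 at its free para carbon with 4-sulfobenzenediazonium chloride (from sulfanilic acid, NaNO2, HCl) in pyridine/THF/aqueous NaOH at 0 °C to give the azo dye 4-[(E)-(3-docosyl-4-hydroxy-5-methoxy-2-methylphenyl)diazenyl]benzenesulfonic acid F3. Cleave the N=N bond with Na2S2O4 in aqueous THF at 60 °C to give 4-amino-2-docosyl-6-methoxy-3-methylphenol F4 and sulfanilic acid. Oxidise F4 with FeCl3 in aqueous HCl/EtOAc at room temperature; the quinone imine hydrolyses to 4 with loss of ammonium chloride. This replaces the radical O2 oxygenation by a polar para-amination and oxidation sequence.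

**Further compounds**
F1 | step 1 | docosanal | CCCCCCCCCCCCCCCCCCCCCC=O
F2 | step 1 | (RS)-4-henicosyl-8-methoxy-5-methyl-2-phenyl-4H-1,3,2-benzodioxaborinine | CCCCCCCCCCCCCCCCCCCCCC1OB(c2ccccc2)Oc2c(OC)ccc(C)c12
F3 | step 2 | 4-[(E)-(3-docosyl-4-hydroxy-5-methoxy-2-methylphenyl)diazenyl]benzenesulfonic acid | CCCCCCCCCCCCCCCCCCCCCCc1c(C)c(/N=N/c2ccc(cc2)S(O)(=O)=O)cc(OC)c1O
F4 | step 2 | 4-amino-2-docosyl-6-methoxy-3-methylphenol | CCCCCCCCCCCCCCCCCCCCCCc1c(C)c(N)cc(OC)c1O
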